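(The readings were computed for substances that don't exist.)

Ash, the run made earlier, shows first end groups and second end groups joining to links; red and violet are the flasks to foresee from it.

| setting | ash | red | violet |
|---|---|---|---|
| first end groups | 0.80 M | 0.80 M | 2.5 M |
| second end groups | 1.2 M | 0.784 M | 0.784 M |
| remark | run made earlier |  |  |
| time |  | 4.0 d | 8.0 d |

- ash (time / h: links / %, first end groups / %): 4.00: 48, 51; 8.00: 66, 32; 12.0: 81, 22; 15.0: 82, 17; 20.0: 88, 11

(standard deviation of a reading: 2 percentage points)

- what was read earlier has a scatter of 2 percentage points, one standard deviation

1. which of the two ends with the higher amount of links, in percent of the first end groups charged ("neither" if they lie within 2 percentage points) (red / violet / neither)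
2. links at the end, in percent of the first end groups charged, red
3. links at the end, in percent of the first end groups charged, violet

In ash, links and first end groups add up to 99.0% at the last reading, so a working law of rate k[first][second] is taken, and that reading gives k = 0.163 L mol⁻¹ h⁻¹. With c the partner's concentration and t the time, red's charge of second end groups gives k·c·t = 12.3, the turnover count N: the lifetimes a group has lived through.

Red looks nearly like ash, with the same charge of first end groups. But in ash the partner stays above a surplus of 0.400 M, whereas in red the charges differ by 0.0160 M, so the partner falls with the group and the share left is 1/(1+N). Ash's last share of 11% would take N = 8.09 on such equal charges, and red has more than that. My reckoning therefore leaves 7.52% of red's first end groups and gives 92.5% links, under the ceiling of 98.0% set by its second end groups.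

In violet, second end groups are the limiting reagent, with a ceiling of 31.4%. Their partner stays above 1.72 M, so N = 53.8 and hardly any of them should remain. My reckoning then puts violet's links at that ceiling and red higher.

The forecast has 91% for red, less than my reckoning, and 31.2% for violet, and says: “Red ends higher in percent terms.”

The flask puts red ahead, with 89.4% against 29.8%.

    first end groups + second end groups → rings, rate k1*[first end groups] as long as [second end groups] is above zero (k = 0.00148 h⁻¹)
    first end groups + second end groups → links (k = 0.169 L mol⁻¹ h⁻¹)

In red, N = 12.3 gave 7.52% of the first end groups left, and the flask holds 7.61%, while links stand at 89.4% beside rings at 2.95%. A neighbouring flask is red with second end groups cut to 0.31 M, which gives a ceiling of 38.7%, and its surplus of 0.490 M first end groups gives its second end groups N = 7.69. At 4.00 d, that neighbour holds 0% of its second end groups and 61.2% of its first end groups, with rings at 3.93% and links at 34.8%.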